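The runs were computed from invented constants.

You start from a ratio: target over other capture product. Suppose the two nucleophiles compete for one short-lived species, like two drains on one tank. That ratio is then the ratio of their two rates at that moment, and it scales with their charges.

in all of them: substrate 0.10 M
- Saturday's: first nucleophile 0.80 equiv; second nucleophile 7 equiv; capture agent 0.010 M; temperature 6 °C; run made earlier
- Monday's: first nucleophile 0.80 equiv; second nucleophile 11 equiv; capture agent 0.010 M; temperature 31 °C; run made earlier
- Friday's: first nucleophile 0.80 equiv; second nucleophile 5 equiv; capture agent 0.015 M; temperature 6 °C; run made earlier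
- blue: first nucleophile 0.800 equiv; second nucleophile 5.00 equiv; capture agent 0.0100 M; temperature 10 °C; time 40 min
- violet: first nucleophile 0.800 equiv; second nucleophile 5.00 equiv; capture agent 0.0100 M; temperature −5 °C; time 40 min
- amber: first nucleophile 0.800 equiv; second nucleophile 5.00 equiv; capture agent 0.0100 M; temperature 40 °C; time 40 min
- green: first nucleophile 0.800 equiv; second nucleophile 5.00 equiv; capture agent 0.0100 M; temperature 25 °C; time 40 min

- Saturday's (time / min: target / %, other capture product / %): 3.00: 0, 0; 10.0: 0.5, 0; 15.0: 0.4, 0; 25.0: 0.4, 0.2; 40.0: 0.5, 0; 50.0: 1.4, 0
- Monday's (time / min: target / %, other capture product / %): 1.00: 0.5, 0.4; 4.00: 3.4, 0.4; 5.00: 4.1, 0; 8.00: 6.0, 1.4; 15.0: 10.0, 1.7; 20.0: 11.2, 2.5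
- Friday's (time / min: target / %, other capture product / %): 4.00: 0.2, 0; 8.00: 0.7, 0; 15.0: 1.2, 0.5; 25.0: 0.2, 0; 50.0: 2.3, 0

(standard deviation of a reading: 0.5 percentage points)

- a species is counted by the substrate in it: one side product counts as two

- the flask with the highest share of target in all that became target or other capture product or solvolysis product or over-reaction product or side product or trapped intermediate ("all alike" if they lie within 1.5 percentage points) (blue / violet / amber / green / all alike)
- share of target in all that became target or other capture product or solvolysis product or over-reaction product or side product or trapped intermediate, blue
- share of target in all that became target or other capture product or solvolysis product or over-reaction product or side product or trapped intermediate, violet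
- share of target in all that became target or other capture product or solvolysis product or over-reaction product or side product or trapped intermediate, amber
- share of target in all that became target or other capture product or solvolysis product or over-reaction product or side product or trapped intermediate, green

1. Monday's last reading gives you a ratio of 4.48, with 11 equiv of second nucleophile against 0.80 equiv of first.

2. Divide out the charges. The ratio times second-nucleophile equivalents over first-nucleophile equivalents is 61.6. This is a selectivity factor: how much faster one equivalent of first nucleophile captures than one equivalent of second.

3. The four flasks carry 5.00 equiv against 0.800 equiv, so the ratio becomes 9.86. Target is then 90.8% of these two products. Every other product lowers that share, so at this selectivity factor it is a ceiling. Carrying it to other temperatures is an assumption, because the cold readings of other capture product lie within a scatter of 0.5 percentage points of zero.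

4. The weak link is the late reading, so reforge it. Monday's readings from 4.00 min to 8.00 min, pooled, give a ratio of 7.50, higher than the 4.48 of the last reading. You read this as target being lost once it has accumulated, so the early ratio is nearer the ratio of rates. The selectivity factor, the early ratio times the charge ratio, is 103. It remains a reading at Monday's 31 °C, resting on small numbers.

5. For the four flasks the ratio is 16.5 and the ceiling 94.3%. I commit to violet, the coldest of the four, close to that ceiling, and to amber, the hottest, furthest below it.

The forecast also chose violet, with blue 68%, violet 71%, amber 58% and green 64%. Its grounds include “so the share cannot exceed about 82%”. My ceiling differs from that figure, since it is the early ratio rescaled to these charges.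

The flasks give violet: blue 92.0%, violet 97.5%, amber 46.3%, green 76.8%.

    substrate → open intermediate (k = 0.0283 min⁻¹, Ea = 94.0 kJ mol⁻¹)
    substrate + target → side product (k = 0.0941 M⁻¹ min⁻¹, Ea = 68.0 kJ mol⁻¹)
    first nucleophile + open intermediate → target (k = 74.9 M⁻¹ min⁻¹, Ea = 41.0 kJ mol⁻¹)
    second nucleophile + open intermediate → other capture product (k = 1.08 M⁻¹ min⁻¹, Ea = 76.0 kJ mol⁻¹)
    open intermediate → solvolysis product (k = 0.413 min⁻¹, Ea = 80.0 kJ mol⁻¹)
    open intermediate + capture agent → trapped intermediate (k = 0.775 M⁻¹ min⁻¹, Ea = 51.0 kJ mol⁻¹)
    second nucleophile + target → over-reaction product (k = 0.0327 M⁻¹ min⁻¹, Ea = 63.0 kJ mol⁻¹)
    (constants at 40 °C)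

In violet, the open intermediate has a half-life of 1.6 min by the step to target at 20.0 min, against 4.9 h by the step to solvolysis product at 40.0 min. Violet's share stands above my ceiling. Reckoned on the charges from the amounts in violet at 400 min, the selectivity factor comes to 602, against my 103 read at Monday's 31 °C, so it did not hold from that temperature to violet's.

In the neighbour flask, violet repeated at 20 °C with the same charges, my selectivity factor of 103 gives a ratio of target to other capture product of 16.5 and a ceiling of 94.3%. The computed neighbour flask shows that ratio at 24.0 and a share of 83.5%.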